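What stays fixed from run to run is the dose, 1.0 M of starting material over 4.0 min, so we compare the runs by their [protic impurity].

| flask | starting material | protic impurity | remark | time |
|---|---|---|---|---|
| zeta | 1 M (fed, over 4.0 min) | 0.28 M | run made earlier; the fed solution adds 0.20 times the starting volume |  |
| epsilon | 1 M (fed, over 4.0 min) | 0.44 M | run made earlier; the fed solution adds 0.20 times the starting volume |  |
| flask | 1.0 M (fed, over 4.0 min) | 0.200 M | the fed solution adds 0.20 times the starting volume | 4.0 min |

| run | time / min | target / % | starting material / % |
|---|---|---|---|
| zeta | 0.833 | 1.3 | 12.8 |
| zeta | 1.50 | 2.5 | 18.9 |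
| zeta | 2.50 | 5.3 | 26.5 |
| zeta | 3.00 | 7.3 | 30.6 |
| zeta | 4.00 | 9.5 | 40.1 |
| zeta | 5.00 | 11.5 | 29.0 |
| epsilon | 0.333 | 0 | 6.2 |
| epsilon | 1.00 | 0.4 | 12.2 |
| epsilon | 1.50 | 2.4 | 15.4 |
| epsilon | 2.50 | 4.4 | 21.7 |
| epsilon | 4.00 | 7.9 | 33.0 |
| epsilon | 5.00 | 10.2 | 21.8 |

(readings scatter by 0.5 percentage points)

- amounts are per litre of the starting volume; all of the dose is in the solution fed
- on the list of suspects stand: starting material + protic impurity -> quenched substrate; target -> over-reaction product; starting material <-> target; isomer of the product B <-> starting material; isomer of the product A <-> isomer of the product B; target <-> isomer of the product A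
- percentages count the whole charge, also what has not yet gone in

1. amount of target in percent of the starting material charged, at 50 s, 2.0 min and 4.0 min

We bracket the end of the feed, where both runs were read at the same time, 4.00 min. From below, the epsilon run, with more impurity, read less target than the zeta run, so for the flask, with less impurity than either, we expect at least the zeta reading of 9.5 %. From above, the flask has 0.0800 M less impurity than the zeta run. On the suspected quench, one impurity takes one starting material, so if every spared molecule became target, the flask would reach 17.5 %.

Logarithms tighten this. From the zeta to the epsilon run, log10 [protic impurity] rises by 0.196 while log10 target at the end of the feed falls by 0.0801. Their ratio, 0.408, is the impurity slope, the apparent order of target in impurity with its minus sign dropped. It is a reading, and it carries the scatter of 0.5 percentage points. Carried down to the flask, it gives 10.9 %, our higher estimate. A straight line in [protic impurity] gives 10.3 %, our lower estimate. Both rest on scattered readings, so they are estimates and not strict bounds.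

The forecast gives 0.9 %, 3.6 % and 10.3 %, saying “Extrapolating from the two runs at 4 min gives about 10.3”. Its last value stands level with our lower estimate.

The flask gives 1.09 %, 4.15 % and 10.8 %, and the equations were these:

    starting material + protic impurity → quenched substrate (k = 0.0516 M⁻¹ s⁻¹)
    target → over-reaction product (k = 0.00316 s⁻¹)
    starting material ⇌ target (K = 0.880, k = 0.00319 s⁻¹)
    isomer of the product B ⇌ starting material (k = 0.00849 s⁻¹)
    isomer of the product A ⇌ isomer of the product B (K = 0.660, k = 0.0104 s⁻¹)
    target ⇌ isomer of the product A (K = 1.21, k = 0.00197 s⁻¹)

At 4.00 min, protic impurity stood at 6.78 % of its own charge in the flask. Taking the flask and the zeta reading as the pair, the impurity slope, again a reading, comes to 0.381, against 0.408 from the zeta and epsilon runs.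

The data are simulated on assumed constants, and the scatter is random.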